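**Plan**

1. Numbering used here: ring carbons C1 (CH carrying the isopropenyl group C15(=C16H2)CH3), C2 (CH2), C3 (C=O), C4, C5 (CH–O), C6 (C=O), C7, C8 (C(CH3)–O), C9, C10 (C=O), C11, C12 (C–CO2Me) = C13, C14; the ether oxygen joins C5 and C8 (oxolan-3-one ring).
2. Enabling feature: C16=C15(CH3)–C1–C2 is a but-3-enyl unit whose C2 end carries the C3 ketone, which is the ring-opened form of a (1-methylcyclopropyl)methyl radical. The retrosynthesis cuts C2–C3 of the 14-membered ring and re-joins C2 to C15 as a temporary cyclopropane, with C3 as a 2-pyridyl thioester and C16 as a bromide.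
3. Further cuts, in order: C12=C13 (Still–Gennari olefination), C11–C12 (phosphonate alkylation), C7–C8 (rhodium carbenoid C–H insertion closing the oxolanone), C4–C5 (auxiliary-controlled alkylation), O–C5 (Williamson ether synthesis), and the cyclopropane methylene C2 (Simmons–Smith).
4. Forward: oxolanone ring first (steps 1–6), keto phosphonate arm (7–9), cyclopropane aldehyde (10–15), union by Z-olefination (16), end-group adjustment (17–20), and the ring-opening macroketonisation closes the 14-membered ring last (21).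
5. Stereochemistry: C8 from (2R)-pent-4-yn-2-ol through C–H insertion with retention; C5 from the (S)-benzyloxazolidinone alkylation; C1 from ligand-controlled cyclopropanation of a Z-allylic alcohol, untouched by the ring opening; C12=C13 geometry from the Still–Gennari reagent.

Key step: step 21

Remark: compounds 1, 2, 4, 7, 17, 20 and 21 are taken as commercially available; the ligand enantiomer in step 12 is the antipode of the one that converts (E)-cinnamyl alcohol into the (1S,2S)-cyclopropane.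

**Route**

Step 1
Reactants: 1 (2R)-pent-4-yn-2-ol; 2 bromoacetic acid
Product: 3 {[(2R)-pent-4-yn-2-yl]oxy}acetic acid
Conditions: NaH (3 equiv), THF, 0 to 60 °C; aq. HCl work-up
Reagents that add atoms: none
Why: Williamson ether synthesis, in which the sodium alkoxide of 1 displaces bromide from sodium bromoacetate; no bond to the carbinol carbon (the future C8) is broken, so its R configuration is retained.

Step 2
Reactants: 3 {[(2R)-pent-4-yn-2-yl]oxy}acetic acid; 4 (4S)-4-benzyl-1,3-oxazolidin-2-one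
Product: 6 (4S)-4-benzyl-3-({[(2R)-pent-4-yn-2-yl]oxy}acetyl)-1,3-oxazolidin-2-one, via pivalic mixed anhydride 5 (not isolated)
Conditions: t-BuCOCl, Et3N, THF, −20 °C; then 4, LiCl, 23 °C
Reagents that add atoms: none
Why: N-acylation of the Evans auxiliary through the pivalic mixed anhydride, which reacts at its less hindered carbonyl, attaches the controller for C5.

Step 3
Reactants: 6 (4S)-4-benzyl-3-({[(2R)-pent-4-yn-2-yl]oxy}acetyl)-1,3-oxazolidin-2-one; 7 prop-2-en-1-yl bromoacetate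
Product: 9 prop-2-en-1-yl (3R)-4-[(4S)-4-benzyl-2-oxo-1,3-oxazolidin-3-yl]-4-oxo-3-{[(2R)-pent-4-yn-2-yl]oxy}butanoate, via sodium enolate 8 (not isolated)
Conditions: NaN(SiMe3)2, THF, −78 °C; then 7, −78 to −45 °C
Reagents that add atoms: none
Why: Evans alkylation, in which the chelated Z sodium enolate is alkylated by the α-bromo ester on the face opposite the benzyl group; this sets C5 as R and brings in C4 and C3 at the carboxyl level.

Step 4
Reactants: 9 prop-2-en-1-yl (3R)-4-[(4S)-4-benzyl-2-oxo-1,3-oxazolidin-3-yl]-4-oxo-3-{[(2R)-pent-4-yn-2-yl]oxy}butanoate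
Product: 11 (2R)-4-oxo-2-{[(2R)-pent-4-yn-2-yl]oxy}-4-(prop-2-en-1-yloxy)butanoic acid, via lithium peroxycarboxylate 10 (not isolated)
Conditions: LiOH, H2O2, THF/H2O, 0 °C; then Na2SO3; aq. HCl
Reagents that add atoms: hydrogen peroxide (OO)
Why: Hydroperoxide cleaves the exocyclic imide carbonyl selectively (standard auxiliary removal) and sulfite reduces the peracid, while the less electrophilic allyl ester and the C5 centre should survive the short exposure at 0 °C.

Step 5
Reactants: 11 (2R)-4-oxo-2-{[(2R)-pent-4-yn-2-yl]oxy}-4-(prop-2-en-1-yloxy)butanoic acid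
Product: 13 prop-2-en-1-yl (3R)-5-diazo-4-oxo-3-{[(2R)-pent-4-yn-2-yl]oxy}pentanoate, via isobutyl carbonic anhydride 12 (not isolated)
Conditions: i-BuOCOCl, N-methylmorpholine, THF, −20 °C; then CH2N2, Et2O, 0 °C
Reagents that add atoms: diazomethane (C=[N+]=[N-])
Why: Acylation of diazomethane by the mixed carbonic anhydride (the first stage of an Arndt–Eistert sequence) gives the α-alkoxy diazoketone and supplies C7 without touching the adjacent stereocentre.

Step 6
Reactants: 13 prop-2-en-1-yl (3R)-5-diazo-4-oxo-3-{[(2R)-pent-4-yn-2-yl]oxy}pentanoate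
Product: 14 prop-2-en-1-yl [(2R,5R)-5-methyl-3-oxo-5-(prop-2-yn-1-yl)oxolan-2-yl]acetate
Conditions: Rh2(OAc)4 (1 mol %), CH2Cl2, 40 °C, slow addition
Reagents that add atoms: none
Why: Rhodium carbenoid 1,5 C–H insertion into the ether methine next to oxygen, a known route to oxolan-3-ones, forms C7–C8 with retention at the inserted carbon, so the quaternary C8 takes its configuration from 1 and C5 is not involved.

Step 7
Reactants: 14 prop-2-en-1-yl [(2R,5R)-5-methyl-3-oxo-5-(prop-2-yn-1-yl)oxolan-2-yl]acetate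
Product: 15 prop-2-en-1-yl [(2R,5R)-5-(3-bromoprop-2-yn-1-yl)-5-methyl-3-oxooxolan-2-yl]acetate
Conditions: N-bromosuccinimide, AgNO3 (10 mol %), acetone, 23 °C
Reagents that add atoms: N-bromosuccinimide (O=C1CCC(=O)N1Br)
Why: Silver-catalysed electrophilic bromination of the terminal alkyne under neutral conditions should leave the ketone, the ester and both stereocentres alone.

Step 8
Reactants: 15 prop-2-en-1-yl [(2R,5R)-5-(3-bromoprop-2-yn-1-yl)-5-methyl-3-oxooxolan-2-yl]acetate
Product: 16 prop-2-en-1-yl [(2R,5S)-5-(3-bromo-2-oxopropyl)-5-methyl-3-oxooxolan-2-yl]acetate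
Conditions: Ph3PAuNTf2 (5 mol %), H2O (3 equiv), ClCH2CH2Cl, 23 °C
Reagents that add atoms: water (O)
Why: Gold-catalysed hydration of a 1-bromoalkyne places the oxygen on the carbon remote from bromine and gives the bromomethyl ketone (C10=O, C11–Br) without base; the descriptor at C8 changes only through the priority rules.

Step 9
Reactants: 16 prop-2-en-1-yl [(2R,5S)-5-(3-bromo-2-oxopropyl)-5-methyl-3-oxooxolan-2-yl]acetate; 17 methyl [bis(2,2,2-trifluoroethoxy)phosphoryl]acetate
Product: 19 prop-2-en-1-yl [(2R,5R)-5-{4-[bis(2,2,2-trifluoroethoxy)phosphoryl]-5-methoxy-2,5-dioxopentyl}-5-methyl-3-oxooxolan-2-yl]acetate (both epimers at the phosphorus-bearing carbon), via sodium phosphonoacetate salt 18 (not isolated)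
Conditions: 17 (2 equiv), NaH (1.8 equiv), THF, 0 °C; then 16, 0 to 23 °C
Reagents that add atoms: none
Why: SN2 alkylation of the soft, weakly basic phosphonoacetate anion by the α-bromo ketone forms C11–C12 and installs the Still–Gennari phosphonate; the new centre at C12 is lost in step 16 and may be a mixture.

Step 10
Reactants: 20 3-{[tert-butyl(dimethyl)silyl]oxy}propanal; 21 ethyl 2-[bis(2,2,2-trifluoroethoxy)phosphoryl]propanoate
Product: 23 ethyl (2Z)-5-{[tert-butyl(dimethyl)silyl]oxy}-2-methylpent-2-enoate, via potassium phosphonate carbanion 22 (not isolated)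
Conditions: KN(SiMe3)2, 18-crown-6, THF, −78 °C; then 20
Reagents that add atoms: none
Why: Still–Gennari olefination, in which the trifluoroethyl phosphonate gives the kinetic Z trisubstituted enoate; this geometry fixes the later cis relationship on the cyclopropane.

Step 11
Reactants: 23 ethyl (2Z)-5-{[tert-butyl(dimethyl)silyl]oxy}-2-methylpent-2-enoate
Product: 24 (2Z)-5-{[tert-butyl(dimethyl)silyl]oxy}-2-methylpent-2-en-1-ol
Conditions: i-Bu2AlH, CH2Cl2, −78 °C; aqueous potassium sodium tartrate work-up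
Reagents that add atoms: none
Why: i-Bu2AlH reduces the conjugated ester to the allylic alcohol by 1,2-addition without isomerising the Z double bond.

Step 12
Reactants: 24 (2Z)-5-{[tert-butyl(dimethyl)silyl]oxy}-2-methylpent-2-en-1-ol
Product: 25 [(1R,2R)-2-(2-{[tert-butyl(dimethyl)silyl]oxy}ethyl)-1-methylcyclopropyl]methanol
Conditions: Zn(CH2I)2·DME (from Et2Zn and CH2I2), (4S,5S)-2-butyl-N,N,N′,N′-tetramethyl-1,3,2-dioxaborolane-4,5-dicarboxamide, CH2Cl2, −10 to 23 °C
Reagents that add atoms: diiodomethane (ICI)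
Why: Dioxaborolane-mediated asymmetric Simmons–Smith cyclopropanation (Charette), in which the zinc carbenoid is delivered to one alkene face through the alkoxide-bound chiral boronate; this sets both ring stereocentres (the future C1 among them), and the stereospecific syn addition turns the Z geometry into the cis arrangement of CH2OH and side chain.

Step 13
Reactants: 25 [(1R,2R)-2-(2-{[tert-butyl(dimethyl)silyl]oxy}ethyl)-1-methylcyclopropyl]methanol
Product: 26 tert-butyl{2-[(1R,2R)-2-{[(4-methoxyphenyl)methoxy]methyl}-2-methylcyclopropyl]ethoxy}dimethylsilane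
Conditions: NaH, 4-methoxybenzyl chloride, Bu4NI (cat.), THF/DMF, 0 to 23 °C
Reagents that add atoms: 4-methoxybenzyl chloride (COc1ccc(CCl)cc1)
Why: Williamson etherification protects the cyclopropylmethanol as a 4-methoxybenzyl ether that is orthogonal to the silyl ether.

Step 14
Reactants: 26 tert-butyl{2-[(1R,2R)-2-{[(4-methoxyphenyl)methoxy]methyl}-2-methylcyclopropyl]ethoxy}dimethylsilane
Product: 27 2-[(1R,2R)-2-{[(4-methoxyphenyl)methoxy]methyl}-2-methylcyclopropyl]ethan-1-ol
Conditions: HF·pyridine, pyridine, THF, 0 to 23 °C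
Reagents that add atoms: none
Why: Buffered fluoride cleaves the primary silyl ether and should leave the benzyl-type ether and the cyclopropane intact.

Step 15
Reactants: 27 2-[(1R,2R)-2-{[(4-methoxyphenyl)methoxy]methyl}-2-methylcyclopropyl]ethan-1-ol
Product: 28 [(1R,2R)-2-{[(4-methoxyphenyl)methoxy]methyl}-2-methylcyclopropyl]acetaldehyde
Conditions: Dess–Martin periodinane, NaHCO3, CH2Cl2, 0 to 23 °C
Reagents that add atoms: none
Why: Dess–Martin oxidation gives the aldehyde (C13) under buffered conditions that do not disturb the ring stereocentres.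

Step 16
Reactants: 19 prop-2-en-1-yl [(2R,5R)-5-{4-[bis(2,2,2-trifluoroethoxy)phosphoryl]-5-methoxy-2,5-dioxopentyl}-5-methyl-3-oxooxolan-2-yl]acetate; 28 [(1R,2R)-2-{[(4-methoxyphenyl)methoxy]methyl}-2-methylcyclopropyl]acetaldehyde
Product: 30 prop-2-en-1-yl [(2R,5R)-5-{(4Z)-4-(methoxycarbonyl)-6-[(1S,2R)-2-{[(4-methoxyphenyl)methoxy]methyl}-2-methylcyclopropyl]-2-oxohex-4-en-1-yl}-5-methyl-3-oxooxolan-2-yl]acetate, via potassium phosphonate carbanion 29 (not isolated)
Conditions: KN(SiMe3)2 (1.0 equiv), 18-crown-6, THF, −78 °C; then 28, −78 °C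
Reagents that add atoms: none
Why: Still–Gennari Horner–Wadsworth–Emmons olefination, in which only the doubly activated C12–H is deprotonated by one equivalent of base and the trifluoroethyl phosphonate should give the Z enoate (ester cis to C14) under kinetic control; the cyclopropane descriptor changes only through the priority rules.

Step 17
Reactants: 30 prop-2-en-1-yl [(2R,5R)-5-{(4Z)-4-(methoxycarbonyl)-6-[(1S,2R)-2-{[(4-methoxyphenyl)methoxy]methyl}-2-methylcyclopropyl]-2-oxohex-4-en-1-yl}-5-methyl-3-oxooxolan-2-yl]acetate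
Product: 31 prop-2-en-1-yl [(2R,5R)-5-{(4Z)-6-[(1S,2R)-2-(hydroxymethyl)-2-methylcyclopropyl]-4-(methoxycarbonyl)-2-oxohex-4-en-1-yl}-5-methyl-3-oxooxolan-2-yl]acetate
Conditions: DDQ, CH2Cl2/pH 7 buffer, 0 °C
Reagents that add atoms: none
Why: Oxidative cleavage of the 4-methoxybenzyl ether by DDQ under buffered conditions frees the C16 alcohol without acid or base.

Step 18
Reactants: 31 prop-2-en-1-yl [(2R,5R)-5-{(4Z)-6-[(1S,2R)-2-(hydroxymethyl)-2-methylcyclopropyl]-4-(methoxycarbonyl)-2-oxohex-4-en-1-yl}-5-methyl-3-oxooxolan-2-yl]acetate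
Product: 32 [(2R,5R)-5-{(4Z)-6-[(1S,2R)-2-(hydroxymethyl)-2-methylcyclopropyl]-4-(methoxycarbonyl)-2-oxohex-4-en-1-yl}-5-methyl-3-oxooxolan-2-yl]acetic acid
Conditions: Pd(PPh3)4 (5 mol %), N-methylaniline, THF, 23 °C
Reagents that add atoms: none
Why: Palladium-catalysed allyl transfer to a weakly basic amine (Tsuji–Trost deallylation) unmasks the C3 acid in the presence of the methyl ester, the ketones and the free alcohol.

Step 19
Reactants: 32 [(2R,5R)-5-{(4Z)-6-[(1S,2R)-2-(hydroxymethyl)-2-methylcyclopropyl]-4-(methoxycarbonyl)-2-oxohex-4-en-1-yl}-5-methyl-3-oxooxolan-2-yl]acetic acid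
Product: 33 S-pyridin-2-yl [(2R,5R)-5-{(4Z)-6-[(1S,2R)-2-(hydroxymethyl)-2-methylcyclopropyl]-4-(methoxycarbonyl)-2-oxohex-4-en-1-yl}-5-methyl-3-oxooxolan-2-yl]ethanethioate
Conditions: 2,2′-dipyridyl disulfide, PPh3, CH2Cl2, 23 °C
Reagents that add atoms: 2,2′-dipyridyl disulfide (c1ccc(SSc2ccccn2)nc1)
Why: Mukaiyama redox condensation converts the acid into the S-2-pyridyl thioester, the acyl partner for nickel, under neutral conditions in which the thiolate outcompetes the primary alcohol as nucleophile.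

Step 20
Reactants: 33 S-pyridin-2-yl [(2R,5R)-5-{(4Z)-6-[(1S,2R)-2-(hydroxymethyl)-2-methylcyclopropyl]-4-(methoxycarbonyl)-2-oxohex-4-en-1-yl}-5-methyl-3-oxooxolan-2-yl]ethanethioate
Product: 34 S-pyridin-2-yl [(2R,5R)-5-{(4Z)-6-[(1S,2R)-2-(bromomethyl)-2-methylcyclopropyl]-4-(methoxycarbonyl)-2-oxohex-4-en-1-yl}-5-methyl-3-oxooxolan-2-yl]ethanethioate
Conditions: CBr4, PPh3, 2,6-lutidine, CH2Cl2, −20 to 0 °C
Reagents that add atoms: carbon tetrabromide (BrC(Br)(Br)Br)
Why: Appel bromination, in which bromide displaces the alkoxyphosphonium ion by SN2 at low temperature in a non-polar medium; this should give the cyclopropylmethyl bromide while suppressing ionisation to homoallyl or cyclobutyl isomers.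

Step 21
Reactants: 34 S-pyridin-2-yl [(2R,5R)-5-{(4Z)-6-[(1S,2R)-2-(bromomethyl)-2-methylcyclopropyl]-4-(methoxycarbonyl)-2-oxohex-4-en-1-yl}-5-methyl-3-oxooxolan-2-yl]ethanethioate
Product: 35 methyl (1R,5Z,8S,12R)-1-methyl-3,10,13-trioxo-8-(prop-1-en-2-yl)-15-oxabicyclo[10.2.1]pentadec-5-ene-5-carboxylate (the target)
Conditions: NiBr2(dme) (30 mol %), 4,4′-di-tert-butyl-2,2′-bipyridine (33 mol %), Zn (5 equiv), N,N-dimethylacetamide, 25 °C, syringe-pump addition to 2 mM
Reagents that add atoms: none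
Why: Proposed new method: zinc reduces nickel to the zerovalent state, which inserts into the C3–S bond of the 2-pyridyl thioester, and halogen abstraction at C16 gives a (1-methylcyclopropyl)methyl radical that opens by strain-driven β-scission of the C15–C2 bond far faster than it can be captured, so that the isopropenyl group and a primary C2 radical appear together and the acylnickel traps C2 and forms C2–C3 by reductive elimination. The closest known reaction type is the nickel-catalysed reductive coupling of alkyl halides with 2-pyridyl thioesters to give ketones, in which cyclopropylmethyl halides serve as radical clocks and deliver ring-opened but-3-enyl ketones. The 14-membered carbocycle closes by capture of the C2 radical at the tethered acylnickel and C(sp3)–C(acyl) reductive elimination, a macrocyclic closure outside the small-ring rules, and the cyclopropane is the only ring that is lost. No stereocentre is made: C1 is a spectator ring carbon that keeps all four substituents, so its configuration from step 12 is carried over unchanged, and C5 and C8 see only neutral conditions. The selectivity needed is scission of C15–C2 and not C15–C1, and the cis relationship between C16 and the C14 chain on the cyclopropane, which raises the transition state leading to the secondary C1 radical, together with the faster capture of the unhindered primary radical, is expected to secure it. High dilution should favour ring closure over oligomerisation, and the ketones, the enoate and the ether bridge should be inert to the neutral zinc and nickel reagents.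

**Compound list**

1 | (2R)-pent-4-yn-2-ol | C#CC[C@@H](C)O | starting material
2 | bromoacetic acid | OC(=O)CBr | starting material
3 | {[(2R)-pent-4-yn-2-yl]oxy}acetic acid | C#CC[C@@H](C)OCC(=O)O | intermediate
4 | (4S)-4-benzyl-1,3-oxazolidin-2-one | O=C1N[C@@H](Cc2ccccc2)CO1 | starting material
5 | {[(2R)-pent-4-yn-2-yl]oxy}acetic pivalic anhydride | C#CC[C@@H](C)OCC(=O)OC(=O)C(C)(C)C | intermediate
6 | (4S)-4-benzyl-3-({[(2R)-pent-4-yn-2-yl]oxy}acetyl)-1,3-oxazolidin-2-one | C#CC[C@@H](C)OCC(=O)N1C(=O)OC[C@@H]1Cc1ccccc1 | intermediate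
7 | prop-2-en-1-yl bromoacetate | C=CCOC(=O)CBr | starting material
8 | sodium (Z)-enolate of 6 | C#CC[C@@H](C)O/C=C(\[O-])N1C(=O)OC[C@@H]1Cc1ccccc1.[Na+] | intermediate
9 | prop-2-en-1-yl (3R)-4-[(4S)-4-benzyl-2-oxo-1,3-oxazolidin-3-yl]-4-oxo-3-{[(2R)-pent-4-yn-2-yl]oxy}butanoate | C=CCOC(=O)C[C@@H](O[C@H](C)CC#C)C(=O)N1C(=O)OC[C@@H]1Cc1ccccc1 | intermediate
10 | lithium (2R)-4-oxo-2-{[(2R)-pent-4-yn-2-yl]oxy}-4-(prop-2-en-1-yloxy)butaneperoxoate | C=CCOC(=O)C[C@@H](O[C@H](C)CC#C)C(=O)O[O-].[Li+] | intermediate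
11 | (2R)-4-oxo-2-{[(2R)-pent-4-yn-2-yl]oxy}-4-(prop-2-en-1-yloxy)butanoic acid | C=CCOC(=O)C[C@@H](O[C@H](C)CC#C)C(=O)O | intermediate
12 | mixed anhydride of 11 with isobutyl hydrogen carbonate | C=CCOC(=O)C[C@@H](O[C@H](C)CC#C)C(=O)OC(=O)OCC(C)C | intermediate
13 | prop-2-en-1-yl (3R)-5-diazo-4-oxo-3-{[(2R)-pent-4-yn-2-yl]oxy}pentanoate | C=CCOC(=O)C[C@@H](O[C@H](C)CC#C)C(=O)C=[N+]=[N-] | intermediate
14 | prop-2-en-1-yl [(2R,5R)-5-methyl-3-oxo-5-(prop-2-yn-1-yl)oxolan-2-yl]acetate | C#CC[C@]1(C)CC(=O)[C@@H](CC(=O)OCC=C)O1 | intermediate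
15 | prop-2-en-1-yl [(2R,5R)-5-(3-bromoprop-2-yn-1-yl)-5-methyl-3-oxooxolan-2-yl]acetate | BrC#CC[C@]1(C)CC(=O)[C@@H](CC(=O)OCC=C)O1 | intermediate
16 | prop-2-en-1-yl [(2R,5S)-5-(3-bromo-2-oxopropyl)-5-methyl-3-oxooxolan-2-yl]acetate | BrCC(=O)C[C@]1(C)CC(=O)[C@@H](CC(=O)OCC=C)O1 | intermediate
17 | methyl [bis(2,2,2-trifluoroethoxy)phosphoryl]acetate | COC(=O)CP(=O)(OCC(F)(F)F)OCC(F)(F)F | starting material
18 | sodium salt of 17 (phosphonoacetate carbanion) | COC(=O)[CH-]P(=O)(OCC(F)(F)F)OCC(F)(F)F.[Na+] | intermediate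
19 | prop-2-en-1-yl [(2R,5R)-5-{4-[bis(2,2,2-trifluoroethoxy)phosphoryl]-5-methoxy-2,5-dioxopentyl}-5-methyl-3-oxooxolan-2-yl]acetate | COC(=O)C(CC(=O)C[C@]1(C)CC(=O)[C@@H](CC(=O)OCC=C)O1)P(=O)(OCC(F)(F)F)OCC(F)(F)F | intermediate
20 | 3-{[tert-butyl(dimethyl)silyl]oxy}propanal | O=CCCO[Si](C)(C)C(C)(C)C | starting material
21 | ethyl 2-[bis(2,2,2-trifluoroethoxy)phosphoryl]propanoate | CCOC(=O)C(C)P(=O)(OCC(F)(F)F)OCC(F)(F)F | starting material
22 | potassium salt of 21 (phosphonate carbanion) | CCOC(=O)[C-](C)P(=O)(OCC(F)(F)F)OCC(F)(F)F.[K+] | intermediate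
23 | ethyl (2Z)-5-{[tert-butyl(dimethyl)silyl]oxy}-2-methylpent-2-enoate | CCOC(=O)/C(C)=C\CCO[Si](C)(C)C(C)(C)C | intermediate
24 | (2Z)-5-{[tert-butyl(dimethyl)silyl]oxy}-2-methylpent-2-en-1-ol | OC/C(C)=C\CCO[Si](C)(C)C(C)(C)C | intermediate
25 | [(1R,2R)-2-(2-{[tert-butyl(dimethyl)silyl]oxy}ethyl)-1-methylcyclopropyl]methanol | OC[C@]1(C)C[C@@H]1CCO[Si](C)(C)C(C)(C)C | intermediate
26 | tert-butyl{2-[(1R,2R)-2-{[(4-methoxyphenyl)methoxy]methyl}-2-methylcyclopropyl]ethoxy}dimethylsilane | COc1ccc(COC[C@]2(C)C[C@@H]2CCO[Si](C)(C)C(C)(C)C)cc1 | intermediate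
27 | 2-[(1R,2R)-2-{[(4-methoxyphenyl)methoxy]methyl}-2-methylcyclopropyl]ethan-1-ol | COc1ccc(COC[C@]2(C)C[C@@H]2CCO)cc1 | intermediate
28 | [(1R,2R)-2-{[(4-methoxyphenyl)methoxy]methyl}-2-methylcyclopropyl]acetaldehyde | COc1ccc(COC[C@]2(C)C[C@@H]2CC=O)cc1 | intermediate
29 | potassium salt of 19 (phosphonate carbanion at C12) | COC(=O)[C-](CC(=O)C[C@]1(C)CC(=O)[C@@H](CC(=O)OCC=C)O1)P(=O)(OCC(F)(F)F)OCC(F)(F)F.[K+] | intermediate
30 | prop-2-en-1-yl [(2R,5R)-5-{(4Z)-4-(methoxycarbonyl)-6-[(1S,2R)-2-{[(4-methoxyphenyl)methoxy]methyl}-2-methylcyclopropyl]-2-oxohex-4-en-1-yl}-5-methyl-3-oxooxolan-2-yl]acetate | COc1ccc(COC[C@]2(C)C[C@@H]2C/C=C(\C(=O)OC)CC(=O)C[C@]3(C)CC(=O)[C@@H](CC(=O)OCC=C)O3)cc1 | intermediate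
31 | prop-2-en-1-yl [(2R,5R)-5-{(4Z)-6-[(1S,2R)-2-(hydroxymethyl)-2-methylcyclopropyl]-4-(methoxycarbonyl)-2-oxohex-4-en-1-yl}-5-methyl-3-oxooxolan-2-yl]acetate | OC[C@]1(C)C[C@@H]1C/C=C(\C(=O)OC)CC(=O)C[C@]2(C)CC(=O)[C@@H](CC(=O)OCC=C)O2 | intermediate
32 | [(2R,5R)-5-{(4Z)-6-[(1S,2R)-2-(hydroxymethyl)-2-methylcyclopropyl]-4-(methoxycarbonyl)-2-oxohex-4-en-1-yl}-5-methyl-3-oxooxolan-2-yl]acetic acid | OC[C@]1(C)C[C@@H]1C/C=C(\C(=O)OC)CC(=O)C[C@]2(C)CC(=O)[C@@H](CC(=O)O)O2 | intermediate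
33 | S-pyridin-2-yl [(2R,5R)-5-{(4Z)-6-[(1S,2R)-2-(hydroxymethyl)-2-methylcyclopropyl]-4-(methoxycarbonyl)-2-oxohex-4-en-1-yl}-5-methyl-3-oxooxolan-2-yl]ethanethioate | OC[C@]1(C)C[C@@H]1C/C=C(\C(=O)OC)CC(=O)C[C@]2(C)CC(=O)[C@@H](CC(=O)Sc3ccccn3)O2 | intermediate
34 | S-pyridin-2-yl [(2R,5R)-5-{(4Z)-6-[(1S,2R)-2-(bromomethyl)-2-methylcyclopropyl]-4-(methoxycarbonyl)-2-oxohex-4-en-1-yl}-5-methyl-3-oxooxolan-2-yl]ethanethioate | BrC[C@]1(C)C[C@@H]1C/C=C(\C(=O)OC)CC(=O)C[C@]2(C)CC(=O)[C@@H](CC(=O)Sc3ccccn3)O2 | intermediate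
35 | methyl (1R,5Z,8S,12R)-1-methyl-3,10,13-trioxo-8-(prop-1-en-2-yl)-15-oxabicyclo[10.2.1]pentadec-5-ene-5-carboxylate | C=C(C)[C@H]1C/C=C(\C(=O)OC)CC(=O)C[C@]2(C)CC(=O)[C@@H](CC(=O)C1)O2 | target

**Summary**

Total step count: 21. Longest linear sequence: 15 steps (steps 1–9 and 16–21).

**Steps most likely to fail, with fallbacks**

Step 21. The ring opening may go the wrong way (scission of C15–C1 to the secondary radical), and coupling between molecules may outrun ring closure. The fallback opens the ring earlier in the polar manifold, where the equilibrium between cyclopropylmethyl and but-3-enyl Grignard reagents lies on the side of the primary alkylmagnesium, and then uses the established nickel-catalysed ketone synthesis from a primary alkyl iodide and a 2-pyridyl thioester. It sets out from 25: CBr4 and PPh3 give {2-[(1R,2R)-2-(bromomethyl)-2-methylcyclopropyl]ethoxy}(tert-butyl)dimethylsilane F1; Mg in THF gives the cyclopropylmethylmagnesium bromide F2, which on warming rearranges to the primary but-3-enylmagnesium bromide F3; I2 gives tert-butyl{[(3R)-3-(iodomethyl)-4-methylpent-4-en-1-yl]oxy}dimethylsilane F4. HF·pyridine then gives (3R)-3-(iodomethyl)-4-methylpent-4-en-1-ol F5 and Dess–Martin periodinane gives (3R)-3-(iodomethyl)-4-methylpent-4-enal F6. Olefination with carbanion 29 as in step 16 gives the iodo enoate allyl ester F7, deallylation as in step 18 gives the iodo acid F8, and thioesterification as in step 19 gives the iodo S-2-pyridyl thioester F9. NiBr2(dme), the bipyridine ligand and Zn at high dilution should then close the same C2–C3 bond, and the fallback comes back to the route at 35.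

Step 6. The rhodium carbenoid may be diverted to the C3 ester carbonyl (a six-membered carbonyl ylide) or to the alkyne instead of inserting into the C8–H bond. The fallback runs the insertion before the ester is present and sets C5 afterwards by auxiliary control. It sets out from mixed anhydride 5 (made from 3 as in step 2): CH2N2 gives 1-diazo-3-{[(2R)-pent-4-yn-2-yl]oxy}propan-2-one F10, and Rh2(OAc)4 gives (5R)-5-methyl-5-(prop-2-yn-1-yl)oxolan-3-one F11. Condensation with (2R)-2-(methoxymethyl)pyrrolidin-1-amine gives the RAMP hydrazone F12; LiN(i-Pr)2 gives the lithium aza-enolate F13 on the oxygen-bearing side; alkylation with 7 gives the alkylated hydrazone F14 (Enders alkylation, with the auxiliary controlling C5). Two-phase hydrolysis with aqueous oxalic acid comes back to the route at 14.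

Step 3. The thermally fragile α-alkoxy enolate may decompose, or attack the ester carbonyl of the bromoacetate, before it is C-alkylated. The fallback uses the much more reactive allyl iodide and then adjusts the oxidation level. It sets out from enolate 8: allyl iodide gives (4S)-4-benzyl-3-[(2R)-2-{[(2R)-pent-4-yn-2-yl]oxy}pent-4-enoyl]-1,3-oxazolidin-2-one F15. Ozonolysis at −78 °C (the alkene reacts before the alkyne) gives the ozonide F16, and PPh3 reduces it to (3R)-4-[(4S)-4-benzyl-2-oxo-1,3-oxazolidin-3-yl]-4-oxo-3-{[(2R)-pent-4-yn-2-yl]oxy}butanal F17. Pinnick oxidation gives (3R)-4-[(4S)-4-benzyl-2-oxo-1,3-oxazolidin-3-yl]-4-oxo-3-{[(2R)-pent-4-yn-2-yl]oxy}butanoic acid F18, and carbodiimide esterification with prop-2-en-1-ol comes back to the route at 9.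

Further compounds
F1 | step 21 | {2-[(1R,2R)-2-(bromomethyl)-2-methylcyclopropyl]ethoxy}(tert-butyl)dimethylsilane | BrC[C@]1(C)C[C@@H]1CCO[Si](C)(C)C(C)(C)C
F2 | step 21 | bromo{[(1R,2R)-2-(2-{[tert-butyl(dimethyl)silyl]oxy}ethyl)-1-methylcyclopropyl]methyl}magnesium | Br[Mg]C[C@]1(C)C[C@@H]1CCO[Si](C)(C)C(C)(C)C
F3 | step 21 | bromo[(2R)-2-(2-{[tert-butyl(dimethyl)silyl]oxy}ethyl)-3-methylbut-3-en-1-yl]magnesium | C=C(C)[C@H](C[Mg]Br)CCO[Si](C)(C)C(C)(C)C
F4 | step 21 | tert-butyl{[(3R)-3-(iodomethyl)-4-methylpent-4-en-1-yl]oxy}dimethylsilane | C=C(C)[C@H](CI)CCO[Si](C)(C)C(C)(C)C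
F5 | step 21 | (3R)-3-(iodomethyl)-4-methylpent-4-en-1-ol | C=C(C)[C@H](CI)CCO
F6 | step 21 | (3R)-3-(iodomethyl)-4-methylpent-4-enal | C=C(C)[C@H](CI)CC=O
F7 | step 21 | prop-2-en-1-yl [(2R,5R)-5-{(4Z,7R)-7-(iodomethyl)-4-(methoxycarbonyl)-8-methyl-2-oxonona-4,8-dien-1-yl}-5-methyl-3-oxooxolan-2-yl]acetate | C=C(C)[C@H](CI)C/C=C(\C(=O)OC)CC(=O)C[C@]1(C)CC(=O)[C@@H](CC(=O)OCC=C)O1
F8 | step 21 | [(2R,5R)-5-{(4Z,7R)-7-(iodomethyl)-4-(methoxycarbonyl)-8-methyl-2-oxonona-4,8-dien-1-yl}-5-methyl-3-oxooxolan-2-yl]acetic acid | C=C(C)[C@H](CI)C/C=C(\C(=O)OC)CC(=O)C[C@]1(C)CC(=O)[C@@H](CC(=O)O)O1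
F9 | step 21 | S-pyridin-2-yl [(2R,5R)-5-{(4Z,7R)-7-(iodomethyl)-4-(methoxycarbonyl)-8-methyl-2-oxonona-4,8-dien-1-yl}-5-methyl-3-oxooxolan-2-yl]ethanethioate | C=C(C)[C@H](CI)C/C=C(\C(=O)OC)CC(=O)C[C@]1(C)CC(=O)[C@@H](CC(=O)Sc2ccccn2)O1
F10 | step 6 | 1-diazo-3-{[(2R)-pent-4-yn-2-yl]oxy}propan-2-one | C#CC[C@@H](C)OCC(=O)C=[N+]=[N-]
F11 | step 6 | (5R)-5-methyl-5-(prop-2-yn-1-yl)oxolan-3-one | C#CC[C@]1(C)CC(=O)CO1
F12 | step 6 | (2R)-2-(methoxymethyl)-N-[(5R)-5-methyl-5-(prop-2-yn-1-yl)oxolan-3-ylidene]pyrrolidin-1-amine | C#CC[C@]1(C)CC(=NN2CCC[C@@H]2COC)CO1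
F13 | step 6 | lithium aza-enolate of F12 (deprotonated at the O-bearing CH2) | C#CC[C@]1(C)CC(=CO1)N([Li])N1CCC[C@@H]1COC
F14 | step 6 | prop-2-en-1-yl [(2R,5R)-3-{[(2R)-2-(methoxymethyl)pyrrolidin-1-yl]imino}-5-methyl-5-(prop-2-yn-1-yl)oxolan-2-yl]acetate | C#CC[C@]1(C)CC(=NN2CCC[C@@H]2COC)[C@@H](CC(=O)OCC=C)O1
F15 | step 3 | (4S)-4-benzyl-3-[(2R)-2-{[(2R)-pent-4-yn-2-yl]oxy}pent-4-enoyl]-1,3-oxazolidin-2-one | C=CC[C@@H](O[C@H](C)CC#C)C(=O)N1C(=O)OC[C@@H]1Cc1ccccc1
F16 | step 3 | (4S)-4-benzyl-3-[(2R)-2-{[(2R)-pent-4-yn-2-yl]oxy}-3-(1,2,4-trioxolan-3-yl)propanoyl]-1,3-oxazolidin-2-one | O=C(N1C(=O)OC[C@@H]1Cc1ccccc1)[C@@H](CC1OCOO1)O[C@H](C)CC#C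
F17 | step 3 | (3R)-4-[(4S)-4-benzyl-2-oxo-1,3-oxazolidin-3-yl]-4-oxo-3-{[(2R)-pent-4-yn-2-yl]oxy}butanal | O=CC[C@@H](O[C@H](C)CC#C)C(=O)N1C(=O)OC[C@@H]1Cc1ccccc1
F18 | step 3 | (3R)-4-[(4S)-4-benzyl-2-oxo-1,3-oxazolidin-3-yl]-4-oxo-3-{[(2R)-pent-4-yn-2-yl]oxy}butanoic acid | OC(=O)C[C@@H](O[C@H](C)CC#C)C(=O)N1C(=O)OC[C@@H]1Cc1ccccc1
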